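The constants of this flask are hidden, but a ratio of two rates, as it stands during the run, can be read from the alpha run, which is this same flask followed for its first minute.

- alpha: Z 37 mM (fed, over 6.0 s); D 3 equiv; G 0.020 equiv; the very flask that is asked about, followed so far
- flask: Z 37 mM (fed, over 6.0 s); D 3.00 equiv; G 0.0200 equiv; time 2.5 min

alpha run (percent of the Z charged)

| time / s | Q / % | Z / % |
|---|---|---|
| 25.0 | 8 | 94 |
| 30.0 | 9 | 90 |
| 40.0 | 18 | 78 |
| 50.0 | 28 | 66 |
| 60.0 | 37 | 51 |

(standard deviation of a reading: 1.5 percentage points)

* the moment within 2.5 min at which there is most Q
* the amount of Q, in percent of the Z charged, at that time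

Z loses some fraction of itself each second, and Q loses some fraction of itself to the missing material. Q stops rising when the two losses are equal in percent per second. So at the peak, Q over Z equals the first fraction over the second, and time has dropped out. Read both fractions from the readings:

Q: missing material 4.00% → 12.0%, mean Q 27.5%, so 0.0145 /s

Z, latest interval: 0.0258 /s

Ratio: 1.77

Call this S, the selectivity factor. It is a reading: the gain in missing material, 8 percentage points, carries a scatter of 3 points.

Two extremes bracket the peak. If S stays flat from the start, the peak is S^(−1/(S−1)), or 47.7%. If the remaining Z turned into Q at once, without loss, Q would reach 88.0%.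

The real flask lies between. Z's fraction read 0.0143 /s from 30.0 s to 40.0 s, and the latest 0.0258 /s is nearly twice that, so the reading of S is not flat. My own reckoning lets S rise once more by that factor:

3.19 gives a peak of 58.9%, with Z at 18.4%

At the latest speed of Z, that comes at 1.36 min, and later if Z slows.

The forecast, reading Z loss as “roughly zero-order or autocatalytic”, gives 54% (45% to 64%) at 1.5 min (1.25 min to 1.85 min), a peak lower than mine.

The flask gives 55.6% at 1.64 min.

    G + L ⇌ J, settled at all times (K = 6.90 × 10⁶ /M)
    Z + D → Q + L (k = 0.0230 /M/s)
    L → X (k = 0.00430 /s)
    D + Q → E (k = 0.130 /M/s)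
    Z + D + L → Q + 2 L (k = 18.0 /M²/s)

At that moment Z is 14.8% and Q 55.6%, so S, as Q over Z, is 3.75, twice the 1.77 read from the run. D stands in all three rates and cancels. S is then the constant of Z + D, plus that of Z + D + L times L, over the constant of D + Q. With L at 25.8 mM this is 3.75. In a second flask with 63 mM of Z and the same equivalents, L stands at 36.7 mM at 2.50 min, which makes S 5.26 at that time, and the best Q of that flask is 67.4%.

The numbers in the tables are calculated on assumed constants; noise was put on by code.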